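The route rests on opening the 1,2-dioxane, via its 4,5-dehydro form, across O2–C3 and O1–C6 into dioxygen and an acyclic diene. The feature exploited lies in ring O1–O2–C3–C4–C5–C6. The two oxygen-bearing carbons C3 and C6 stand 1,4 to each other and show their chain substituents C2 and C7 on the same ring face. These are the outward-pointing groups of a (3E,5E)-diene. One suprafacial singlet-oxygen [4+2] addition therefore makes the ring, both C–O bonds and both stereocentres, quaternary C6 included. The precursor 12 is the (8R)-4,6,8-trimethyl-16-phenylhexadeca-3,5-diene with C1 as a TBDPS ether, its two alkene geometries fixed by syn carboalumination and syn hydrozirconation.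

Key step: step 7

Remarks:
- **Numbering.** Atoms are numbered along the C16 chain from the carboxyl carbon C1. O2 is bonded to C3 and O1 to C6.
- **Configuration.** The target is (3S,4S,6R,8R). C2, C7 and the C4 methyl lie on one ring face; H3, H4 and the C6 methyl lie on the other.
- **Assumption.** (R)-Citronellal is used in its high-ee commercial grade, because C8 is never touched again and fixes the enantiomeric purity of 18.
- **SMILES convention.** In zirconocene species each cyclopentadienyl ring is written as a sigma-bonded C5H5 group.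

Step 1
Reactants: 1 (R)-citronellal; 2 6-phenylhex-1-ene
Product: 3 (3R,6E)-3-methyl-11-phenylundec-6-enal (E/Z mixture; E isomer drawn)
Conditions: 2 (3 equiv), second-generation Hoveyda–Grubbs catalyst (3 mol %), 1,4-benzoquinone (10 mol %), CH2Cl2, 40 °C, argon sweep
Reagents that add atoms: none
Why: Olefin cross-metathesis: the prenyl-type trisubstituted alkene of 1 does not homodimerise, the cheap terminal alkene is used in excess, escape of gaseous 2-methylpropene drives the exchange, benzoquinone suppresses chain-walking, the hydrocarbon dimer of 2 is far less polar than aldehyde 3, the alkene geometry is erased in step 2, and C8 (β to the aldehyde) is untouched.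

Step 2
Reactants: 3 (3R,6E)-3-methyl-11-phenylundec-6-enal
Product: 4 (3R)-3-methyl-11-phenylundecanal
Conditions: H2 (1 atm), 10% Pd/C, EtOAc, rt
Reagents that add atoms: none
Why: Heterogeneous catalytic hydrogenation saturates the disubstituted alkene and completes the eight-CH2 tether, while an aliphatic aldehyde and the phenyl ring survive these mild conditions in a non-alcoholic solvent.

Step 3
Reactants: 4 (3R)-3-methyl-11-phenylundecanal
Product: 5 (4R)-4-methyl-12-phenyldodec-1-yne
Conditions: dimethyl (1-diazo-2-oxopropyl)phosphonate, K2CO3, MeOH, 0 °C to rt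
Reagents that add atoms: dimethyl (1-diazo-2-oxopropyl)phosphonate, COP(=O)(OC)C(=[N+]=[N-])C(C)=O
Why: The Ohira–Bestmann variant of the Seyferth–Gilbert homologation turns the aldehyde carbon into C6 and adds C5 as the terminal alkyne carbon under mild carbonate base, and the stereocentre, being β to the carbonyl, cannot epimerise.

Step 4
Reactants: 5 (4R)-4-methyl-12-phenyldodec-1-yne
Product: 7 (1E,4R)-1-iodo-2,4-dimethyl-12-phenyldodec-1-ene, via alkenyldimethylalane 6 (not isolated)
Conditions: Me3Al (2.5 equiv), Cp2ZrCl2 (0.25 equiv), CH2Cl2, 0 °C to rt; then I2, THF, −30 to 0 °C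
Reagents that add atoms: trimethylaluminium, C[Al](C)C; iodine, II
Why: Negishi zirconium-catalysed carboalumination adds methyl and aluminium syn across the terminal alkyne, with methyl on the internal carbon C6 and aluminium on C5, and iodinolysis with retention gives the (E)-iodide in which C7 is trans to iodine.

Step 5
Reactants: 8 pent-3-yn-1-ol
Product: 9 tert-butyl(pent-3-yn-1-yloxy)diphenylsilane
Conditions: TBDPSCl, imidazole, CH2Cl2, 0 °C to rt
Reagents that add atoms: tert-butyl(chloro)diphenylsilane, CC(C)(C)[Si](Cl)(c1ccccc1)c1ccccc1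
Why: Imidazole-promoted silylation of a primary alcohol installs a group that is inert to zirconium hydride, zinc and palladium reagents, singlet oxygen and diimide, adds a UV handle for HPLC, and adds bulk to the C2 arm that later shields one ring face.

Step 6
Reactants: 9 tert-butyl(pent-3-yn-1-yloxy)diphenylsilane; 7 (1E,4R)-1-iodo-2,4-dimethyl-12-phenyldodec-1-ene
Product: 12 tert-butyl{[(3E,5E,8R)-4,6,8-trimethyl-16-phenylhexadeca-3,5-dien-1-yl]oxy}diphenylsilane, via alkenylzirconocene chloride 10 (not isolated), via alkenylzinc chloride 11 (not isolated)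
Conditions: 9 (1.5 equiv), Cp2ZrHCl, THF, 50 °C; ZnCl2, THF, 0 °C; then 7, Pd(PPh3)4 (5 mol %), rt
Reagents that add atoms: none
Why: Hydrozirconation adds H and Zr syn across the alkyne and, on warming with a slight excess of Cp2ZrHCl, equilibrates zirconium to the less hindered methyl-bearing carbon C4 (10); transmetalation to zinc (11) speeds up the Negishi coupling of this α-branched alkenyl metal with 7 at zerovalent palladium, and both partners keep their geometry, which gives the (3E,5E)-diene.

Step 7
Reactants: 12 tert-butyl{[(3E,5E,8R)-4,6,8-trimethyl-16-phenylhexadeca-3,5-dien-1-yl]oxy}diphenylsilane; 13 dioxygen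
Product: 14 tert-butyl(2-{(3S,6R)-4,6-dimethyl-6-[(2R)-2-methyl-10-phenyldecyl]-3,6-dihydro-1,2-dioxin-3-yl}ethoxy)diphenylsilane
Conditions: O2, tetraphenylporphyrin (1 mol %), visible light, CH2Cl2, −78 °C; silica filtration, then preparative HPLC
Reagents that add atoms: dioxygen 13, O=O
Why: Energy transfer from photoexcited tetraphenylporphyrin raises 13 to its singlet state, which adds suprafacially to C3 and C6 of the s-cis rotamer of 12 in a concerted, possibly asynchronous [4π+2π] event that forms O2–C3 and O1–C6 together and moves the remaining double bond to C4=C5. The closest known reaction type is the dye-sensitised photooxygenation (hetero-Diels–Alder reaction with singlet oxygen) of acyclic 1,3-dienes, dienes with a fully substituted terminus included, to 3,6-dihydro-1,2-dioxines. The one new ring, six-membered O1–O2–C3–C4–C5–C6, is closed by cycloaddition, both ring bonds arising at once, not by a stepwise exo or endo cyclisation. C3 and C6 are controlled relative to each other by the alkene geometries alone, because the outward groups C2 (from 3E) and C7 (from 5E) must end on one ring face and the inward H3 and C6 methyl on the other. Neither diene face is favoured by remote C8, so 14 (3S,6R,8R) should form beside its (3R,6S,8R) isomer and has to be taken out by preparative HPLC. The step needs periselectivity for [4+2] addition over the Schenck ene reaction at the allylic C–H bonds of C2, C7 and the two methyl groups, and this is served by the C4 methyl, which collides with the C6 methyl in the s-trans rotamer and so keeps a skewed s-cis rotamer populated, by the electron-rich tetraalkyl diene, and by the aprotic medium at low temperature.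

Step 8
Reactants: 14 tert-butyl(2-{(3S,6R)-4,6-dimethyl-6-[(2R)-2-methyl-10-phenyldecyl]-3,6-dihydro-1,2-dioxin-3-yl}ethoxy)diphenylsilane
Product: 15 tert-butyl(2-{(3S,4S,6R)-4,6-dimethyl-6-[(2R)-2-methyl-10-phenyldecyl]-1,2-dioxan-3-yl}ethoxy)diphenylsilane
Conditions: KO2CN=NCO2K (large excess, in portions), AcOH (slow addition), CH2Cl2/MeOH, 0 °C to rt, repeated until conversion is complete; chromatography
Reagents that add atoms: none
Why: Diimide reduction transfers two hydrogens to C4=C5 in a concerted syn fashion and leaves the O–O bond alone; delivery should come from the ring face that shows only H3 and the C6 methyl, since the other face is covered by the C2 and C7 arms (one of them pseudoaxial in either half-chair), which puts H4 cis to H3 and sets (4S), while the slow trisubstituted alkene explains the repeated charges of reagent.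

Step 9
Reactants: 15 tert-butyl(2-{(3S,4S,6R)-4,6-dimethyl-6-[(2R)-2-methyl-10-phenyldecyl]-1,2-dioxan-3-yl}ethoxy)diphenylsilane
Product: 16 2-{(3S,4S,6R)-4,6-dimethyl-6-[(2R)-2-methyl-10-phenyldecyl]-1,2-dioxan-3-yl}ethanol
Conditions: Bu4NF, AcOH (1:1), THF, 0 °C to rt
Reagents that add atoms: none
Why: Fluoride-induced Si–O cleavage frees the primary alcohol, and the AcOH buffer keeps the medium from becoming basic enough to remove H3 and start a Kornblum–DeLaMare-type opening of the peroxide; no stereocentre is involved.

Step 10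
Reactants: 16 2-{(3S,4S,6R)-4,6-dimethyl-6-[(2R)-2-methyl-10-phenyldecyl]-1,2-dioxan-3-yl}ethanol
Product: 18 2-{(3S,4S,6R)-4,6-dimethyl-6-[(2R)-2-methyl-10-phenyldecyl]-1,2-dioxan-3-yl}acetic acid, via dioxanylacetaldehyde 17 (not isolated)
Conditions: TEMPO (20 mol %), PhI(OAc)2 (2.5 equiv), MeCN/H2O (1:1), rt
Reagents that add atoms: water, O
Why: Oxoammonium-catalysed oxidation (TEMPO, with PhI(OAc)2 as terminal oxidant) takes the primary alcohol through aldehyde 17 and its hydrate to the acid in one flask under weakly acidic conditions, so the β-peroxy aldehyde never meets base (no E1cB loss of the C3–O2 bond) and the dialkyl peroxide and the benzylic CH2 are left alone.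

Compound list
1 | (R)-citronellal, (3R)-3,7-dimethyloct-6-enal | C[C@H](CCC=C(C)C)CC=O | starting material
2 | 6-phenylhex-1-ene | C=CCCCCc1ccccc1 | starting material
3 | (3R,6E)-3-methyl-11-phenylundec-6-enal (E/Z mixture, E drawn) | C[C@H](CC/C=C/CCCCc1ccccc1)CC=O | intermediate
4 | (3R)-3-methyl-11-phenylundecanal | C[C@H](CCCCCCCCc1ccccc1)CC=O | intermediate
5 | (4R)-4-methyl-12-phenyldodec-1-yne | C[C@H](CCCCCCCCc1ccccc1)CC#C | intermediate
6 | [(1E,4R)-2,4-dimethyl-12-phenyldodec-1-en-1-yl]dimethylalane | C[C@H](CCCCCCCCc1ccccc1)C/C(C)=C/[Al](C)C | intermediate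
7 | (1E,4R)-1-iodo-2,4-dimethyl-12-phenyldodec-1-ene | C[C@H](CCCCCCCCc1ccccc1)C/C(C)=C/I | intermediate
8 | pent-3-yn-1-ol | CC#CCCO | starting material
9 | tert-butyl(pent-3-yn-1-yloxy)diphenylsilane | CC#CCCO[Si](c1ccccc1)(c1ccccc1)C(C)(C)C | intermediate
10 | chlorobis(cyclopentadienyl)[(2E)-5-(tert-butyldiphenylsilyloxy)pent-2-en-2-yl]zirconium | Cl[Zr](C1C=CC=C1)(C1C=CC=C1)/C(C)=C/CCO[Si](c1ccccc1)(c1ccccc1)C(C)(C)C | intermediate
11 | chloro[(2E)-5-(tert-butyldiphenylsilyloxy)pent-2-en-2-yl]zinc | Cl[Zn]/C(C)=C/CCO[Si](c1ccccc1)(c1ccccc1)C(C)(C)C | intermediate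
12 | tert-butyl{[(3E,5E,8R)-4,6,8-trimethyl-16-phenylhexadeca-3,5-dien-1-yl]oxy}diphenylsilane | C[C@H](CCCCCCCCc1ccccc1)C/C(C)=C/C(C)=C/CCO[Si](c1ccccc1)(c1ccccc1)C(C)(C)C | intermediate
13 | dioxygen | O=O | starting material
14 | tert-butyl(2-{(3S,6R)-4,6-dimethyl-6-[(2R)-2-methyl-10-phenyldecyl]-3,6-dihydro-1,2-dioxin-3-yl}ethoxy)diphenylsilane | C[C@H](CCCCCCCCc1ccccc1)C[C@]1(C)C=C(C)[C@H](CCO[Si](c2ccccc2)(c2ccccc2)C(C)(C)C)OO1 | intermediate
15 | tert-butyl(2-{(3S,4S,6R)-4,6-dimethyl-6-[(2R)-2-methyl-10-phenyldecyl]-1,2-dioxan-3-yl}ethoxy)diphenylsilane | C[C@H](CCCCCCCCc1ccccc1)C[C@]1(C)C[C@H](C)[C@H](CCO[Si](c2ccccc2)(c2ccccc2)C(C)(C)C)OO1 | intermediate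
16 | 2-{(3S,4S,6R)-4,6-dimethyl-6-[(2R)-2-methyl-10-phenyldecyl]-1,2-dioxan-3-yl}ethanol | C[C@H](CCCCCCCCc1ccccc1)C[C@]1(C)C[C@H](C)[C@H](CCO)OO1 | intermediate
17 | 2-{(3S,4S,6R)-4,6-dimethyl-6-[(2R)-2-methyl-10-phenyldecyl]-1,2-dioxan-3-yl}acetaldehyde | C[C@H](CCCCCCCCc1ccccc1)C[C@]1(C)C[C@H](C)[C@H](CC=O)OO1 | intermediate
18 | 2-{(3S,4S,6R)-4,6-dimethyl-6-[(2R)-2-methyl-10-phenyldecyl]-1,2-dioxan-3-yl}acetic acid | C[C@H](CCCCCCCCc1ccccc1)C[C@]1(C)C[C@H](C)[C@H](CC(=O)O)OO1 | target

Total step count: 10. Longest linear sequence: 9 (steps 1 to 4 and 6 to 10).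

Steps most likely to fail

1. **Step 7.**
   - What may go wrong: allylic hydrogen abstraction by singlet oxygen (the ene pathway) may outrun ring closure, and the two ring-face isomers may fail to separate as lipophilic silyl ethers.
   - The fallback sets out from 12 and comes back at 18. The oxidation level of C1 is raised before oxygen is brought in, so a different, less ene-prone diene meets singlet oxygen.
   - Bu4NF in THF should free (3E,5E,8R)-4,6,8-trimethyl-16-phenylhexadeca-3,5-dien-1-ol F1. TEMPO/PhI(OAc)2 in aqueous MeCN should carry it through (3E,5E,8R)-4,6,8-trimethyl-16-phenylhexadeca-3,5-dienal F2 to (3E,5E,8R)-4,6,8-trimethyl-16-phenylhexadeca-3,5-dienoic acid F3.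
   - Photooxygenation of F3 (O2, tetraphenylporphyrin, light, CH2Cl2, low temperature) should give 2-{(3S,6R)-4,6-dimethyl-6-[(2R)-2-methyl-10-phenyldecyl]-3,6-dihydro-1,2-dioxin-3-yl}acetic acid F4. It is parted from its ring-face isomer by reversed-phase HPLC. Diimide reduction as in step 8 then leads straight to 18.
   - Why it should help: the carboxymethyl arm lowers the electron density of C3=C4 and of the C2–H bonds, which should close one ene channel. The polar acids should be easier to part. Neither fluoride nor an oxidant ever meets the peroxide.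

2. **Step 8.**
   - What may go wrong: hydrogen delivery may discriminate poorly between the two ring faces, and slow turnover at the trisubstituted alkene may leave unreduced material, so isomers travel together with 15.
   - The fallback sets out from crude 15 and comes back at 16. Purification is moved from chromatography of silyl ethers to a covalent chiral derivative.
   - Crude 15 is desilylated as in step 9. The alcohol mixture is acylated with (1S)-camphanic chloride (pyridine, CH2Cl2, 0 °C) to give 2-{(3S,4S,6R)-4,6-dimethyl-6-[(2R)-2-methyl-10-phenyldecyl]-1,2-dioxan-3-yl}ethyl (1S,4R)-4,7,7-trimethyl-3-oxo-2-oxabicyclo[2.2.1]heptane-1-carboxylate F5.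
   - The rigid chiral acyl group close to the ring should magnify the differences between C4 epimers, unreduced material and any ring-face isomer left from step 7. Crystallisation or chromatography should then deliver one isomer.
   - Methanolysis (K2CO3, MeOH, 0 °C) returns pure 16.

3. **Step 6.**
   - What may go wrong: zirconium may partly settle on C3 instead of C4 (regiochemical leakage), and left-over hydride may strip iodine from 7. Both faults would be carried into the diene.
   - The fallback sets out from 9 and 5 and comes back at 12. The polarity of the coupling is reversed.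
   - 9 is hydrozirconated with a clear excess of Cp2ZrHCl at 50 °C until 10 is fully equilibrated. It is quenched with I2 to give tert-butyl{[(3E)-4-iodopent-3-en-1-yl]oxy}diphenylsilane F6, which is purified to regiochemical homogeneity at this cheap stage.
   - Alkyne 5 is carboaluminated as in step 4 to alane 6, which is not iodinated. It is treated with ZnCl2 in THF to give chloro[(1E,4R)-2,4-dimethyl-12-phenyldodec-1-en-1-yl]zinc F7 and coupled in the same flask with F6 under Pd(PPh3)4.
   - The nucleophile is now the unhindered alkenyl metal, no hydride is present during the coupling, and iodide 7 is bypassed.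

Further compounds
F1 | step 7 | (3E,5E,8R)-4,6,8-trimethyl-16-phenylhexadeca-3,5-dien-1-ol | C[C@H](CCCCCCCCc1ccccc1)C/C(C)=C/C(C)=C/CCO
F2 | step 7 | (3E,5E,8R)-4,6,8-trimethyl-16-phenylhexadeca-3,5-dienal | C[C@H](CCCCCCCCc1ccccc1)C/C(C)=C/C(C)=C/CC=O
F3 | step 7 | (3E,5E,8R)-4,6,8-trimethyl-16-phenylhexadeca-3,5-dienoic acid | C[C@H](CCCCCCCCc1ccccc1)C/C(C)=C/C(C)=C/CC(=O)O
F4 | step 7 | 2-{(3S,6R)-4,6-dimethyl-6-[(2R)-2-methyl-10-phenyldecyl]-3,6-dihydro-1,2-dioxin-3-yl}acetic acid | C[C@H](CCCCCCCCc1ccccc1)C[C@]1(C)C=C(C)[C@H](CC(=O)O)OO1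
F5 | step 8 | 2-{(3S,4S,6R)-4,6-dimethyl-6-[(2R)-2-methyl-10-phenyldecyl]-1,2-dioxan-3-yl}ethyl (1S,4R)-4,7,7-trimethyl-3-oxo-2-oxabicyclo[2.2.1]heptane-1-carboxylate | C[C@H](CCCCCCCCc1ccccc1)C[C@]1(C)C[C@H](C)[C@H](CCOC(=O)[C@@]23CC[C@@](C)(C(=O)O2)C3(C)C)OO1
F6 | step 6 | tert-butyl{[(3E)-4-iodopent-3-en-1-yl]oxy}diphenylsilane | I/C(C)=C/CCO[Si](c1ccccc1)(c1ccccc1)C(C)(C)C
F7 | step 6 | chloro[(1E,4R)-2,4-dimethyl-12-phenyldodec-1-en-1-yl]zinc | C[C@H](CCCCCCCCc1ccccc1)C/C(C)=C/[Zn]Cl
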